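**Retrosynthetic overview**

- Target 12 is cut first at its two labile ethers (the 5-OMe peri to the C4 carbonyl and a 5'-O-benzyl group), then at the C2–C1' bond between ring C and ring B. This gives 3,5,7,8-tetramethoxychromone 7 (C2–H) and aryl bromide 9.
- The strategy rests on C3 of ring C carrying OMe. C2–H is then the only C–H of the pyranone ring; it sits next to O1, is vinylogous to the C4 carbonyl and is flanked by the coordinating 3-OMe, so it can be zincated and arylated last.
- Ring C is closed onto ring A from the ω-methoxy ketone 4 with a one-carbon amide acetal, which supplies C2 and allows the O1–C2 bond to form. Ketone 4 comes from 1,2,3,5-tetramethoxybenzene by acylation and cleavage of the buttressed ortho ether.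
- Ring order: rings A and B are bought as benzenes, ring C is built on ring A (steps 3–4), ring B is attached to C2 in step 6.

Key step: step 6

Remark on the chemistry: the double bond of enaminone 6 is drawn Z (NMe2 trans to the aroyl group) by analogy with related enaminones, and this geometry is lost in step 4. Zinc species 10 is drawn as the monomeric chloride without its LiCl.

**Route**

Step 1
Reactants: 1 1,2,3,5-tetramethoxybenzene; 2 methoxyacetyl chloride
Product: 3 2-methoxy-1-(2,3,4,6-tetramethoxyphenyl)ethan-1-one
Conditions: AlCl3 (1.2 equiv), CH2Cl2, −10 → 0 °C, short reaction time; cold dilute HCl work-up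
Reagents that add atoms: none
Why: Friedel–Crafts acylation at one of the two equivalent free positions, each ortho to two OMe groups and para to a third, so only one aryl ketone can form.

Step 2
Reactants: 3 2-methoxy-1-(2,3,4,6-tetramethoxyphenyl)ethan-1-one
Product: 4 1-(2-hydroxy-3,4,6-trimethoxyphenyl)-2-methoxyethan-1-one
Conditions: BCl3 (1.2 equiv), CH2Cl2, −78 → 0 °C; aqueous HCl work-up
Reagents that add atoms: none
Why: Chelation-assisted Lewis-acid ether cleavage, in which BCl3 bound to the ketone oxygen should cleave an ortho aryl methyl ether through a six-membered boron chelate; of the two ortho ethers the 2-OMe, wedged between the acyl group and the 3-OMe and twisted out of the ring plane, is the more basic and more strained, while the aliphatic CH2–OMe and the non-chelated 3- and 4-OMe groups should stay intact at this temperature.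

Step 3
Reactants: 4 1-(2-hydroxy-3,4,6-trimethoxyphenyl)-2-methoxyethan-1-one; 5 N,N-dimethylformamide dimethyl acetal
Product: 6 (Z)-3-(dimethylamino)-1-(2-hydroxy-3,4,6-trimethoxyphenyl)-2-methoxyprop-2-en-1-one
Conditions: 5 (3 equiv), toluene, 100 °C, with removal of MeOH
Reagents that add atoms: none
Why: Amide-acetal condensation (enaminone formation) at the only enolisable position, the methylene between the ketone and the side-chain OMe; the hydrogen-bonded ortho phenol is expected to resist O-methylation by the acetal under these conditions.

Step 4
Reactants: 6 (Z)-3-(dimethylamino)-1-(2-hydroxy-3,4,6-trimethoxyphenyl)-2-methoxyprop-2-en-1-one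
Product: 7 3,5,7,8-tetramethoxy-4H-chromen-4-one (3,5,7,8-tetramethoxychromone, C2–H)
Conditions: conc. aqueous HCl, CH2Cl2, 25–40 °C
Reagents that add atoms: none
Why: Acid-promoted conjugate addition of the phenol oxygen to the β-amino enone carbon followed by elimination of dimethylamine (addition–elimination) should close ring C as the aromatic 4-pyranone, the standard enaminone-to-chromone cyclisation.

Step 5
Reactants: 8 3-bromo-4-methoxyphenol
Product: 9 4-(benzyloxy)-2-bromo-1-methoxybenzene (4-benzyloxy-2-bromoanisole)
Conditions: BnBr, K2CO3, DMF, 25 °C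
Reagents that add atoms: benzyl bromide, BrCc1ccccc1
Why: Williamson ether synthesis on the only acidic OH; the benzyl ether masks the phenol that would otherwise quench the organozinc in step 6.

Step 6
Reactants: 7 3,5,7,8-tetramethoxy-4H-chromen-4-one; 9 4-(benzyloxy)-2-bromo-1-methoxybenzene
Product: 11 2-[5-(benzyloxy)-2-methoxyphenyl]-3,5,7,8-tetramethoxy-4H-chromen-4-one (5'-benzyloxy-3,5,7,8,2'-pentamethoxyflavone), via C2-zincated chromone 10 (not isolated)
Conditions: TMPZnCl·LiCl (TMP = 2,2,6,6-tetramethylpiperidid-1-yl; 1.3 equiv), THF, 25 °C; then 9, Pd(OAc)2 (4 mol%), SPhos (8 mol%), THF, 50 °C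
Reagents that add atoms: none
Why: TMPZnCl·LiCl should remove the only ring C proton, C2–H, which is vinylic, attached to the carbon next to O1, vinylogous to the C4 carbonyl and flanked by the coordinating 3-OMe, giving the C2-zinc chromone 10, a covalent organozinc too mild to add to a C4 carbonyl or to open the pyranone. Zerovalent palladium formed in the flask from Pd(OAc)2 and SPhos inserts into the C–Br bond of 9, the chromonyl group passes from zinc to palladium, and reductive elimination joins C2 of ring C to C1' of ring B. The closest known reaction type is the zincation of chromones with TMP-zinc amides followed by Negishi coupling to flavones, applied here to a 3-methoxy, fully oxygenated chromone. No ring closes and no stereocentre is formed. The selectivity needed is C2–H over the ring A C6–H between the 5- and 7-OMe groups; a zinc amide of this strength does not metalate dimethoxyarenes at 25 °C, so the far more acidic pyranone C–H should react, and because C3 carries OMe no C2/C3 choice arises. The bulky, electron-rich biaryl phosphine is chosen because both carbons being joined carry an ortho methoxy group.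

Step 7
Reactants: 11 2-[5-(benzyloxy)-2-methoxyphenyl]-3,5,7,8-tetramethoxy-4H-chromen-4-one
Product: 12 5-hydroxy-2-(5-hydroxy-2-methoxyphenyl)-3,7,8-trimethoxy-4H-chromen-4-one (5,5'-dihydroxy-3,7,8,2'-tetramethoxyflavone)
Conditions: BCl3 (4 equiv), pentamethylbenzene (3 equiv), CH2Cl2, −78 → 0 °C; then MeOH, aqueous HCl
Reagents that add atoms: none
Why: Lewis-acid dealkylation, in which BCl3 cleaves the aryl benzyl ether already at low temperature (the benzyl cation being trapped by pentamethylbenzene in a Friedel–Crafts alkylation) and, on warming, the 5-OMe through the six-membered chelate with the C4 carbonyl, whereas the 3-OMe (less favourable five-membered chelate, carbonyl already tied up by boron) and the non-chelated 7-, 8- and 2'-OMe groups should survive.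

**Compound list**

1 | 1,2,3,5-tetramethoxybenzene | COc1cc(OC)c(OC)c(OC)c1 | starting material
2 | methoxyacetyl chloride | COCC(=O)Cl | starting material
3 | 2-methoxy-1-(2,3,4,6-tetramethoxyphenyl)ethan-1-one | COCC(=O)c1c(OC)c(OC)c(OC)cc1OC | intermediate
4 | 1-(2-hydroxy-3,4,6-trimethoxyphenyl)-2-methoxyethan-1-one | COCC(=O)c1c(O)c(OC)c(OC)cc1OC | intermediate
5 | N,N-dimethylformamide dimethyl acetal | COC(OC)N(C)C | starting material
6 | (Z)-3-(dimethylamino)-1-(2-hydroxy-3,4,6-trimethoxyphenyl)-2-methoxyprop-2-en-1-one | CO/C(=C\N(C)C)C(=O)c1c(O)c(OC)c(OC)cc1OC | intermediate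
7 | 3,5,7,8-tetramethoxy-4H-chromen-4-one | COc1cc(OC)c2c(=O)c(OC)coc2c1OC | intermediate
8 | 3-bromo-4-methoxyphenol | COc1ccc(O)cc1Br | starting material
9 | 4-(benzyloxy)-2-bromo-1-methoxybenzene | COc1ccc(OCc2ccccc2)cc1Br | intermediate
10 | chloro(3,5,7,8-tetramethoxy-4-oxo-4H-chromen-2-yl)zinc, formed as its LiCl complex | COc1cc(OC)c2c(=O)c(OC)c([Zn]Cl)oc2c1OC | intermediate
11 | 2-[5-(benzyloxy)-2-methoxyphenyl]-3,5,7,8-tetramethoxy-4H-chromen-4-one | COc1ccc(OCc2ccccc2)cc1-c1oc2c(OC)c(OC)cc(OC)c2c(=O)c1OC | intermediate
12 | 5-hydroxy-2-(5-hydroxy-2-methoxyphenyl)-3,7,8-trimethoxy-4H-chromen-4-one (5,5'-dihydroxy-3,7,8,2'-tetramethoxyflavone) | COc1ccc(O)cc1-c1oc2c(OC)c(OC)cc(O)c2c(=O)c1OC | target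

**Step count**

Total steps: 7. Longest linear sequence: 6 (steps 1, 2, 3, 4, 6, 7); step 5 is the one-step side branch.

**Steps most likely to fail, with fallbacks**

Step 6. Transmetalation and reductive elimination between two carbons that each carry an ortho methoxy group may be too slow. Protodezincation on work-up and homocoupling of the aryl bromide would then dominate, or the zincation itself may stall on the electron-rich chromone. The fallback builds the flavone by the classical acyl-transfer route and needs no metalation. It sets out from 4 and 9 and comes back at 11. Bromine–lithium exchange on 9 (n-BuLi, THF, −78 °C) and carboxylation with CO2 would give 5-(benzyloxy)-2-methoxybenzoic acid F1. Esterification of the phenol of 4 with F1 (EDC·HCl, DMAP, CH2Cl2) would give 3,5,6-trimethoxy-2-(methoxyacetyl)phenyl 5-(benzyloxy)-2-methoxybenzoate F2. A Baker–Venkataraman acyl shift (KOH, pyridine, 50 °C) would give 1-[5-(benzyloxy)-2-methoxyphenyl]-3-(2-hydroxy-3,4,6-trimethoxyphenyl)-2-methoxypropane-1,3-dione F3, racemic at its enolisable C2. Cyclodehydration of F3 (TsOH·H2O, toluene, 80 °C) would close ring C with ring B already in place and deliver 11.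

Step 7. Dealkylation may overrun, with loss of the 3-OMe through its five-membered chelate or of the crowded 8-OMe. The benzyl cation may also alkylate the electron-rich rings if trapping is incomplete. The fallback separates the two deprotections into orthogonal operations. It sets out from 11 and comes back at 12. Hydrogenolysis (H2, Pd/C (palladium metal on carbon), EtOAc–MeOH, 25 °C) would give 2-(5-hydroxy-2-methoxyphenyl)-3,5,7,8-tetramethoxy-4H-chromen-4-one F4. The chelated 5-OMe alone would then be cleaved with the milder AlCl3 in MeCN at 25–40 °C, followed by dilute HCl to break the aluminium chelate, giving 12.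

Step 3. Condensation at the α-methoxy methylene may be sluggish, and prolonged heating may let the acetal O-methylate the phenol, which would block ring closure. The fallback brings in C2 as a formyl group instead of an enaminone. It sets out from 4 and comes back at 7, bypassing 6. Claisen formylation of 4 with ethyl formate and NaH (THF, 0 → 25 °C), then acidification, would give 2-hydroxy-3,5,7,8-tetramethoxychroman-4-one F5, the cyclic hemiacetal of the α-formyl ketone, as a racemic mixture of diastereomers. Dehydration of F5 with HCl in AcOH would remove both stereocentres and give chromone 7.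

**Further compounds**

F1 | step 6 | 5-(benzyloxy)-2-methoxybenzoic acid | COc1ccc(OCc2ccccc2)cc1C(=O)O
F2 | step 6 | 3,5,6-trimethoxy-2-(methoxyacetyl)phenyl 5-(benzyloxy)-2-methoxybenzoate | COCC(=O)c1c(OC(=O)c2cc(OCc3ccccc3)ccc2OC)c(OC)c(OC)cc1OC
F3 | step 6 | 1-[5-(benzyloxy)-2-methoxyphenyl]-3-(2-hydroxy-3,4,6-trimethoxyphenyl)-2-methoxypropane-1,3-dione (racemic) | COC(C(=O)c1cc(OCc2ccccc2)ccc1OC)C(=O)c1c(O)c(OC)c(OC)cc1OC
F4 | step 7 | 2-(5-hydroxy-2-methoxyphenyl)-3,5,7,8-tetramethoxy-4H-chromen-4-one | COc1ccc(O)cc1-c1oc2c(OC)c(OC)cc(OC)c2c(=O)c1OC
F5 | step 3 | 2-hydroxy-3,5,7,8-tetramethoxychroman-4-one (racemic mixture of diastereomers) | COC1C(O)Oc2c(OC)c(OC)cc(OC)c2C1=O
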